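**Retrosynthetic overview**

1. Lobatin B ⇐ its 8,9-diol, by acylation of the less hindered 8-OH.
2. Diol ⇐ a bicyclic dilactone epoxy ketone (key step). The C2 enolate of the C1 methyl ketone attacks C3 of a temporary seven-membered O8–C3 lactone, which ring-expands to the ten-membered carbocycle (C2–C3); the C3 enolate oxygen then opens the C9–C10 epoxide at C10 (furanone, O–C10). Enabling feature: O8 is tied to C3 through the chain C4=C5–C6–C7 (a seven-membered lactone with the Z alkene in the ring), C2 hangs on the same C8 through C9–C10–C1, and the C9,C10-epoxide lies α,β to the C1 ketone.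
3. Seven-membered lactone ⇐ ring-closing metathesis (C4=C5) of a C8 methacrylate; epoxide ⇐ Sharpless epoxidation directed by a C1 hydroxyl; methacrylate ⇐ Mitsunobu inversion at C8.
4. C7–C8 bond and α-methylene lactone ⇐ allylboration of an (E)-enal (C8, C9, C10, C14, C1, C2) with a butenolide allylboronate (C5–C7, C11–C13); C6 from an asymmetric alkynylation.
5. Ring order: γ-lactone (butenolide, then α-methylene lactone) → temporary seven-membered lactone → ten-membered carbocycle and furanone together.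

Key step: step 14

Remark: locants C1–C15 are those of the germacrane skeleton of the target (C1 ketone, C2=C3 furanone alkene, C4=C5 alkene, C6 lactone carbinol, C8 ester carbinol, C9 carbinol, C10 quaternary carbon, C11–C13 lactone carbons, C14 methyl on C10, C15 methyl on C4).

Assumption: the (S,S)-enantiomer of ProPhenol is taken to give the (4R)-carbinol in step 4; if the sense is the opposite, the (R,R)-ligand is used with no other change.

**Route**

Step 1
Reactants: 1 (R)-but-3-yn-2-ol
Product: 2 (R)-tert-butyl(but-3-yn-2-yloxy)dimethylsilane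
Conditions: TBSCl, imidazole, DMF, 0 °C to rt
Reagents that add atoms: tert-butyldimethylsilyl chloride, CC(C)(C)[Si](C)(C)Cl
Why: Standard silylation of a secondary alcohol that leaves the stereocentre (later C1) untouched.

Step 2
Reactants: 2 (R)-tert-butyl(but-3-yn-2-yloxy)dimethylsilane
Product: 4 (2E,4R)-4-[(tert-butyldimethylsilyl)oxy]-3-methylpent-2-en-1-ol, via alkenylalane 3 (not isolated)
Conditions: AlMe3, Cp2ZrCl2 (0.25 equiv), ClCH2CH2Cl, 0 °C to rt; then n-BuLi, THF, −78 °C; (CH2O)n, −78 °C to rt; aq. HCl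
Reagents that add atoms: trimethylaluminium, C[Al](C)C; formaldehyde (as paraformaldehyde), C=O
Why: Negishi zirconium-catalysed carboalumination adds methyl and aluminium syn across the terminal alkyne (methyl to the internal carbon), and the derived alanate is hydroxymethylated with retention, which fixes the E-trisubstituted C9=C10 alkene.

Step 3
Reactants: 4 (2E,4R)-4-[(tert-butyldimethylsilyl)oxy]-3-methylpent-2-en-1-ol
Product: 5 (2E,4R)-4-[(tert-butyldimethylsilyl)oxy]-3-methylpent-2-enal
Conditions: MnO2, CH2Cl2, rt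
Reagents that add atoms: none
Why: Allylic oxidation with MnO2 should stop at the enal without E/Z isomerisation.

Step 4
Reactants: 6 (E)-but-2-enal; 7 methyl prop-2-ynoate
Product: 8 methyl (4R,5E)-4-hydroxyhept-5-en-2-ynoate
Conditions: Me2Zn, (S,S)-ProPhenol (10 mol %), Ph3P=O (20 mol %), toluene, 4 °C; aq. NH4Cl
Reagents that add atoms: none
Why: Trost's ProPhenol–zinc asymmetric alkynylation of an α,β-unsaturated aldehyde, in which the chiral dinuclear zinc catalyst selects the aldehyde face and so sets C6.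

Step 5
Reactants: 8 methyl (4R,5E)-4-hydroxyhept-5-en-2-ynoate
Product: 9 methyl (4R,5E)-4-[(triethylsilyl)oxy]hept-5-en-2-ynoate
Conditions: TESCl, imidazole, CH2Cl2, 0 °C
Reagents that add atoms: chlorotriethylsilane, CC[Si](Cl)(CC)CC
Why: Silylation of the propargylic alcohol, which prevents premature lactonisation in the next step.

Step 6
Reactants: 9 methyl (4R,5E)-4-[(triethylsilyl)oxy]hept-5-en-2-ynoate
Product: 11 methyl (2Z,4R,5E)-2-[(4,4,5,5-tetramethyl-1,3,2-dioxaborolan-2-yl)methyl]-4-[(triethylsilyl)oxy]hepta-2,5-dienoate, via α-alumino enoate 10 (not isolated)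
Conditions: iBu2AlH, HMPA, THF, 0 °C; then ICH2Bpin, 0 °C to rt
Reagents that add atoms: 2-(iodomethyl)-4,4,5,5-tetramethyl-1,3,2-dioxaborolane, ICB1OC(C)(C)C(C)(C)O1
Why: Conjugate hydroalumination of the ynoate (syn addition, aluminium on the α-carbon) followed by C-alkylation with the iodomethylboronate is the known entry to 3-substituted 2-alkoxycarbonyl allylboronates, and the syn addition places C6 cis to the ester.

Step 7
Reactants: 11 methyl (2Z,4R,5E)-2-[(4,4,5,5-tetramethyl-1,3,2-dioxaborolan-2-yl)methyl]-4-[(triethylsilyl)oxy]hepta-2,5-dienoate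
Product: 12 (5R)-5-[(1E)-prop-1-en-1-yl]-3-[(4,4,5,5-tetramethyl-1,3,2-dioxaborolan-2-yl)methyl]furan-2(5H)-one
Conditions: TsOH·H2O (10 mol %), wet MeOH, 0 °C to rt
Reagents that add atoms: none
Why: Acid-catalysed desilylation followed by spontaneous lactonisation of the Z-configured γ-hydroxy enoate closes the butenolide.

Step 8
Reactants: 12 (5R)-5-[(1E)-prop-1-en-1-yl]-3-[(4,4,5,5-tetramethyl-1,3,2-dioxaborolan-2-yl)methyl]furan-2(5H)-one; 5 (2E,4R)-4-[(tert-butyldimethylsilyl)oxy]-3-methylpent-2-enal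
Product: 14 (4R,5R)-4-[(1S,2E,4R)-4-[(tert-butyldimethylsilyl)oxy]-1-hydroxy-3-methylpent-2-en-1-yl]-3-methylidene-5-[(1E)-prop-1-en-1-yl]oxolan-2-one, via pinacol borate 13 (not isolated)
Conditions: Sc(OTf)3 (10 mol %), toluene, 0 °C to rt; aq. NaHCO3
Reagents that add atoms: none
Why: Lewis-acid-catalysed allylboration of an aldehyde by a 2-alkoxycarbonyl allylboronate through a closed chair transition state, in which the aldehyde should add to C7 anti to the C6 propenyl group (trans lactone) and the ring-fixed E-type allyl unit should give the anti C6/O8 relationship, that is the C8 epimer of the target.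

Step 9
Reactants: 14 (4R,5R)-4-[(1S,2E,4R)-4-[(tert-butyldimethylsilyl)oxy]-1-hydroxy-3-methylpent-2-en-1-yl]-3-methylidene-5-[(1E)-prop-1-en-1-yl]oxolan-2-one; 15 2-methylprop-2-enoic acid
Product: 16 (1R,2E,4R)-4-[(tert-butyldimethylsilyl)oxy]-3-methyl-1-[(2R,3S)-4-methylidene-5-oxo-2-[(1E)-prop-1-en-1-yl]oxolan-3-yl]pent-2-en-1-yl 2-methylprop-2-enoate
Conditions: PPh3, DIAD, toluene, 0 °C to rt
Reagents that add atoms: none
Why: Mitsunobu esterification installs the methacrylate and inverts C8 by SN2 displacement to the configuration of the target.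

Step 10
Reactants: 16 (1R,2E,4R)-4-[(tert-butyldimethylsilyl)oxy]-3-methyl-1-[(2R,3S)-4-methylidene-5-oxo-2-[(1E)-prop-1-en-1-yl]oxolan-3-yl]pent-2-en-1-yl 2-methylprop-2-enoate
Product: 17 (1R,2E,4R)-4-hydroxy-3-methyl-1-[(2R,3S)-4-methylidene-5-oxo-2-[(1E)-prop-1-en-1-yl]oxolan-3-yl]pent-2-en-1-yl 2-methylprop-2-enoate
Conditions: HF·pyridine, pyridine, THF, 0 °C to rt
Reagents that add atoms: none
Why: Buffered fluoride desilylation of the secondary silyl ether, to which both esters and the exocyclic methylene should be inert.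

Step 11
Reactants: 17 (1R,2E,4R)-4-hydroxy-3-methyl-1-[(2R,3S)-4-methylidene-5-oxo-2-[(1E)-prop-1-en-1-yl]oxolan-3-yl]pent-2-en-1-yl 2-methylprop-2-enoate
Product: 18 (S)-[(2R,3R)-3-[(1R)-1-hydroxyethyl]-3-methyloxiran-2-yl][(2R,3S)-4-methylidene-5-oxo-2-[(1E)-prop-1-en-1-yl]oxolan-3-yl]methyl 2-methylprop-2-enoate
Conditions: Ti(OiPr)4 (0.5 equiv), D-(−)-diisopropyl tartrate (0.6 equiv), t-BuOOH, 4 Å MS, CH2Cl2, −20 °C
Reagents that add atoms: tert-butyl hydroperoxide, CC(C)(C)OO
Why: Sharpless titanium–tartrate epoxidation of a secondary allylic alcohol, in which the (R)-carbinol at C1 and D-(−)-tartrate are the matched pair that should deliver the erythro epoxide, so C9 and C10 are set and only the alkene next to the free hydroxyl reacts.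

Step 12
Reactants: 18 (S)-[(2R,3R)-3-[(1R)-1-hydroxyethyl]-3-methyloxiran-2-yl][(2R,3S)-4-methylidene-5-oxo-2-[(1E)-prop-1-en-1-yl]oxolan-3-yl]methyl 2-methylprop-2-enoate
Product: 19 (S)-[(2R,3S)-3-acetyl-3-methyloxiran-2-yl][(2R,3S)-4-methylidene-5-oxo-2-[(1E)-prop-1-en-1-yl]oxolan-3-yl]methyl 2-methylprop-2-enoate
Conditions: Dess–Martin periodinane, NaHCO3, CH2Cl2, 0 °C to rt
Reagents that add atoms: none
Why: Dess–Martin oxidation of an epoxy alcohol to the α,β-epoxy ketone, which removes the auxiliary stereocentre at C1 without touching the epoxide.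

Step 13
Reactants: 19 (S)-[(2R,3S)-3-acetyl-3-methyloxiran-2-yl][(2R,3S)-4-methylidene-5-oxo-2-[(1E)-prop-1-en-1-yl]oxolan-3-yl]methyl 2-methylprop-2-enoate
Product: 20 bicyclic dilactone: α-methylene-γ-butyrolactone trans-fused at C6–C7 to a seven-membered 4-methyl-α,β-unsaturated lactone (O8–C3, C4=C5 Z), carrying on C8 the (2R,3S)-3-acetyl-3-methyloxiran-2-yl group (6R,7S,8S,9R,10S)
Conditions: second-generation Hoveyda–Grubbs catalyst (10 mol %), toluene (0.003 M), 80 °C
Reagents that add atoms: none
Why: Ring-closing metathesis between the methacrylate and the C6 propenyl group forms the seven-membered lactone, the ring enforcing the Z geometry of C4=C5; it is run after the epoxidation so that no C9=C10 alkene can compete for a five-membered ring.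

Step 14
Reactants: 20 bicyclic dilactone epoxy ketone
Product: 23 8-O-deacyl-lobatin B (the 8,9-diol; 6R,7R,8S,9R,10R), via lithium enolate 21 (not isolated), via β-diketonate 22 (not isolated)
Conditions: LiN(SiMe3)2 (1.05 equiv), THF (0.005 M), −78 °C to rt; AcOH
Reagents that add atoms: none
Why: Proposed new method: LiN(SiMe3)2 removes a C2 proton (C10 is quaternary and neither lactone has an α-hydrogen) to give enolate 21, whose carbon adds to the ε-lactone carbonyl C3 through a seven-membered cyclic transition state; the bridged tetrahedral intermediate collapses with loss of the C8 alkoxide, so the O8–C3 lactone is ring-expanded to the ten-membered carbocycle as β-diketonate 22 (closure by exo-trig addition to C=O followed by C3–O8 fragmentation, so no medium-ring transition state is needed). The closest known reaction is the Baker–Venkataraman O→C acyl transfer (an intramolecular Claisen condensation), here on an aliphatic lactone. The diketonate oxygen on C3 then displaces the epoxide oxygen at C10, the carbon α to the C1 carbonyl, in a 5-exo-tet closure of the furanone, as in the O-alkylation that ends a Feist–Bénary synthesis or the cyclisation of α′-halo-1,3-diketones to 3(2H)-furanones. C10 is the only stereocentre made and is set by SN2 inversion of the (9R,10S)-epoxide, while C6, C7 and C8 are untouched and O9 stays on C9 as the free hydroxyl. The step needs C2–C3 attack at the ε-lactone and not at the γ-lactone carbonyl (seven- against eight-membered transition state, secured by the O8 tether) and O–C10 rather than O–C9 closure (5-exo against 6-endo, helped by lithium bridging the freed 8-OH and the epoxide oxygen as in distal openings of 2,3-epoxy alcohols). Payne migration and over-enolisation should be held back because the C8 alkoxide and any excess base are quenched at once by the far more acidic β-diketone.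

Step 15
Reactants: 23 8-O-deacyl-lobatin B
Product: 24 lobatin B
Conditions: 3-methylbutanoic anhydride (1.1 equiv), 2,4,6-collidine, DMAP (5 mol %), CH2Cl2, −40 °C
Reagents that add atoms: 3-methylbutanoic anhydride, CC(C)CC(=O)OC(=O)CC(C)C
Why: DMAP-catalysed acylation should take the C8 hydroxyl, because the C9 hydroxyl is neopentylic (next to the quaternary bridgehead C10) and the stereocentres are not touched.

**Compound list**

1 | (R)-but-3-yn-2-ol | C[C@@H](O)C#C | starting material
2 | (R)-tert-butyl(but-3-yn-2-yloxy)dimethylsilane | C[C@@H](O[Si](C)(C)C(C)(C)C)C#C | intermediate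
3 | [(1E,3R)-3-[(tert-butyldimethylsilyl)oxy]-2-methylbut-1-en-1-yl]dimethylalumane | C[C@@H](O[Si](C)(C)C(C)(C)C)/C(C)=C/[Al](C)C | intermediate (not isolated)
4 | (2E,4R)-4-[(tert-butyldimethylsilyl)oxy]-3-methylpent-2-en-1-ol | C[C@@H](O[Si](C)(C)C(C)(C)C)/C(C)=C/CO | intermediate
5 | (2E,4R)-4-[(tert-butyldimethylsilyl)oxy]-3-methylpent-2-enal | C[C@@H](O[Si](C)(C)C(C)(C)C)/C(C)=C/C=O | intermediate
6 | (E)-but-2-enal | C/C=C/C=O | starting material
7 | methyl prop-2-ynoate | C#CC(=O)OC | starting material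
8 | methyl (4R,5E)-4-hydroxyhept-5-en-2-ynoate | C/C=C/[C@@H](O)C#CC(=O)OC | intermediate
9 | methyl (4R,5E)-4-[(triethylsilyl)oxy]hept-5-en-2-ynoate | C/C=C/[C@@H](O[Si](CC)(CC)CC)C#CC(=O)OC | intermediate
10 | methyl (2E,4R,5E)-2-(diisobutylalumanyl)-4-[(triethylsilyl)oxy]hepta-2,5-dienoate | C/C=C/[C@@H](O[Si](CC)(CC)CC)/C=C(/[Al](CC(C)C)CC(C)C)C(=O)OC | intermediate (not isolated)
11 | methyl (2Z,4R,5E)-2-[(4,4,5,5-tetramethyl-1,3,2-dioxaborolan-2-yl)methyl]-4-[(triethylsilyl)oxy]hepta-2,5-dienoate | C/C=C/[C@@H](O[Si](CC)(CC)CC)/C=C(/CB1OC(C)(C)C(C)(C)O1)C(=O)OC | intermediate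
12 | (5R)-5-[(1E)-prop-1-en-1-yl]-3-[(4,4,5,5-tetramethyl-1,3,2-dioxaborolan-2-yl)methyl]furan-2(5H)-one | C/C=C/[C@H]1OC(=O)C(CB2OC(C)(C)C(C)(C)O2)=C1 | intermediate
13 | pinacol borate of 14 (O8–B) | C=C1C(=O)O[C@H](/C=C/C)[C@H]1[C@@H](OB2OC(C)(C)C(C)(C)O2)/C=C(C)/[C@@H](C)O[Si](C)(C)C(C)(C)C | intermediate (not isolated)
14 | (4R,5R)-4-[(1S,2E,4R)-4-[(tert-butyldimethylsilyl)oxy]-1-hydroxy-3-methylpent-2-en-1-yl]-3-methylidene-5-[(1E)-prop-1-en-1-yl]oxolan-2-one | C=C1C(=O)O[C@H](/C=C/C)[C@H]1[C@@H](O)/C=C(C)/[C@@H](C)O[Si](C)(C)C(C)(C)C | intermediate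
15 | 2-methylprop-2-enoic acid | CC(=C)C(=O)O | starting material
16 | (1R,2E,4R)-4-[(tert-butyldimethylsilyl)oxy]-3-methyl-1-[(2R,3S)-4-methylidene-5-oxo-2-[(1E)-prop-1-en-1-yl]oxolan-3-yl]pent-2-en-1-yl 2-methylprop-2-enoate | C=C1C(=O)O[C@H](/C=C/C)[C@H]1[C@H](OC(=O)C(C)=C)/C=C(C)/[C@@H](C)O[Si](C)(C)C(C)(C)C | intermediate
17 | (1R,2E,4R)-4-hydroxy-3-methyl-1-[(2R,3S)-4-methylidene-5-oxo-2-[(1E)-prop-1-en-1-yl]oxolan-3-yl]pent-2-en-1-yl 2-methylprop-2-enoate | C=C1C(=O)O[C@H](/C=C/C)[C@H]1[C@H](OC(=O)C(C)=C)/C=C(C)/[C@@H](C)O | intermediate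
18 | (S)-[(2R,3R)-3-[(1R)-1-hydroxyethyl]-3-methyloxiran-2-yl][(2R,3S)-4-methylidene-5-oxo-2-[(1E)-prop-1-en-1-yl]oxolan-3-yl]methyl 2-methylprop-2-enoate | C=C1C(=O)O[C@H](/C=C/C)[C@H]1[C@H](OC(=O)C(C)=C)[C@H]2O[C@]2(C)[C@@H](C)O | intermediate
19 | (S)-[(2R,3S)-3-acetyl-3-methyloxiran-2-yl][(2R,3S)-4-methylidene-5-oxo-2-[(1E)-prop-1-en-1-yl]oxolan-3-yl]methyl 2-methylprop-2-enoate | C=C1C(=O)O[C@H](/C=C/C)[C@H]1[C@H](OC(=O)C(C)=C)[C@H]2O[C@]2(C)C(C)=O | intermediate
20 | bicyclic dilactone epoxy ketone (α-methylene-γ-butyrolactone trans-fused to the seven-membered O8–C3 lactone; 6R,7S,8S,9R,10S) | C=C1C(=O)O[C@@H]2/C=C(/C)C(=O)O[C@H]([C@H]3O[C@]3(C)C(C)=O)[C@@H]12 | intermediate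
21 | lithium enolate of 20 (C1–C2) | C=C1C(=O)O[C@@H]2/C=C(/C)C(=O)O[C@H]([C@H]3O[C@]3(C)C(=C)[O-])[C@@H]12.[Li+] | intermediate (not isolated)
22 | ten-membered 1,3-diketone with 8-OH and 9,10-epoxide, as its lithium enolate | C=C1C(=O)O[C@@H]2/C=C(/C)C(=O)C=C([O-])[C@@]3(C)O[C@@H]3[C@@H](O)[C@@H]12.[Li+] | intermediate (not isolated)
23 | 8-O-deacyl-lobatin B (8,9-diol; 6R,7R,8S,9R,10R) | C=C1C(=O)O[C@@H]2/C=C(/C)C3=CC(=O)[C@](C)(O3)[C@H](O)[C@@H](O)[C@@H]12 | intermediate
24 | lobatin B (6R,7S,8S,9R,10R; C4=C5 Z) | C=C1C(=O)O[C@@H]2/C=C(/C)C3=CC(=O)[C@](C)(O3)[C@H](O)[C@@H](OC(=O)CC(C)C)[C@@H]12 | target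

**Step count**

Total: 15 steps (3 to enal 5, 4 to allylboronate 12, 8 after their union). Longest linear sequence: 12 steps (steps 4–15).

**Steps most likely to fail, with fallbacks**

1. Step 14 (key step). The enolate may be lost by proton transfer to the lactone γ-positions before it reaches C3, or the diketonate may close 6-endo at C9 to a pyranone. Fallback with known reactions, from 18 back to 23, taking the ring oxygen from a tertiary hydroxyl:
 - The epoxide of 18 is hydrolysed under acid catalysis (aq. HClO4, THF; water enters at the tertiary carbon with inversion) to the 1,9,10-triol F1.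
 - The less hindered C1 carbinol is oxidised (TEMPO, PhI(OAc)2) to the α-hydroxy methyl ketone F2.
 - Excess LiN(SiMe3)2 moves the methacryloyl group from oxygen to C2 in the open chain (Claisen-type O→C acyl migration), and TsOH then closes the furanone by the classical cyclodehydration of an α′-hydroxy-1,3-diketone, giving the 5-isopropenyl furanone diol F3.
 - Ring-closing metathesis (second-generation Hoveyda–Grubbs catalyst, high dilution) between the isopropenyl and the C6 propenyl groups closes the ten-membered ring to 23.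

2. Step 15. Acylation may be unselective between the two secondary hydroxyls, and the ester may migrate from O8 to O9. Fallback from 20 back to 24, differentiating the oxygens by timing:
 - The cascade is stopped after the ring expansion (−78 °C, AcOH quench) and 22 is isolated in its neutral diketone form, in which O8–H is the only hydroxyl.
 - It is acylated with 3-methylbutanoic anhydride and DMAP to the diketone 8-isovalerate F4.
 - The furanone is then closed by Lewis-acid-promoted 5-exo opening of the epoxide (Sc(OTf)3, CH2Cl2), which frees the 9-OH last and gives 24 directly.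

3. Step 9. The hindered allylic carbinol may react by SN2′ attack, by elimination to a diene, or with incomplete inversion. Fallback from 9 back to 16, making the C8 configuration directly so that no inversion is needed:
 - The vinylalane from 9 is trapped with Bu3SnCH2I to give the allylstannane ester F5.
 - TsOH in MeOH gives the stannylmethyl butenolide F6.
 - BF3·OEt2-promoted addition of F6 to enal 5 through an open antiperiplanar transition state is syn-selective and should give the (8R)-alcohol F7.
 - F7 is esterified with methacryloyl chloride (Et3N, DMAP) with retention to 16.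

Further compounds
F1 | step 14 | 1,9,10-triol from hydrolysis of the epoxide of 18 (C9 retained, C10 inverted; 8-methacrylate) | C=C1C(=O)O[C@H](/C=C/C)[C@H]1[C@H](OC(=O)C(C)=C)[C@@H](O)[C@@](C)(O)[C@@H](C)O
F2 | step 14 | 9,10-dihydroxy C1 methyl ketone (8-methacrylate) | C=C1C(=O)O[C@H](/C=C/C)[C@H]1[C@H](OC(=O)C(C)=C)[C@@H](O)[C@@](C)(O)C(C)=O
F3 | step 14 | open-chain 5-isopropenyl-3(2H)-furanone 8,9-diol on the α-methylene lactone | C=C1C(=O)O[C@H](/C=C/C)[C@H]1[C@H](O)[C@@H](O)[C@@]1(C)OC(C(C)=C)=CC1=O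
F4 | step 15 | ten-membered 1,3-diketone 9,10-epoxide 8-(3-methylbutanoate) | C=C1C(=O)O[C@@H]2/C=C(/C)C(=O)CC(=O)[C@@]3(C)O[C@@H]3[C@@H](OC(=O)CC(C)C)[C@@H]12
F5 | step 9 | methyl (2E,4R,5E)-2-[(tributylstannyl)methyl]-4-[(triethylsilyl)oxy]hepta-2,5-dienoate | C/C=C/[C@@H](O[Si](CC)(CC)CC)/C=C(/C[Sn](CCCC)(CCCC)CCCC)C(=O)OC
F6 | step 9 | (5R)-5-[(1E)-prop-1-en-1-yl]-3-[(tributylstannyl)methyl]furan-2(5H)-one | C/C=C/[C@H]1OC(=O)C(C[Sn](CCCC)(CCCC)CCCC)=C1
F7 | step 9 | C8 epimer of 14 ((8R)-alcohol) | C=C1C(=O)O[C@H](/C=C/C)[C@H]1[C@H](O)/C=C(C)/[C@@H](C)O[Si](C)(C)C(C)(C)C
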